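The plan rests on opening each outer ring E between C2 and C3. Its O-bearing carbons C2, C4, C6 and H-bearing carbons C3, C5 follow the 1,3,5-oxygen rhythm of a folded triketide. C1, which holds ring D, is then merely the alpha carbon of an arylacetic ester. The crowded D–E bond (four ortho oxygens) thus exists before ring E does. The precursor is a methyl 2-aryl-3,5-dioxohexanoate carried as its 3-O-methyl enol ether. Under methoxide its terminal CH3 carbon attacks the ester carbon, and tautomerisation delivers the aromatic ring in one operation. Two D–E phenols are finally joined to an A–B–C dibromide and all methyl ethers are cleaved.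

Key step: step 7

Ring letters: A is the 3,5-dihydroxyphenoxy ring. B is the central ring with three aryloxy groups and one OH. C denotes the two 2,6-dihydroxy-1,4-dioxygenated rings, D the two pentasubstituted rings, and E the two terminal 2,4,6-trihydroxyphenyl rings. The target has no stereocentre, and because ring E is symmetric it has no stereogenic axis.

Remark on the design: in a free 2-aryl-3,5-dioxohexanoate, H-2 and H-4 are lost long before H-6.
- A polyanion would therefore hold the ester carbonyl inside an unreactive enolate.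
- Milder base would let the C5 enolate oxygen lactonise to a 4-hydroxypyranone whose anion does not reopen.
- The route passes through that lactone on purpose, caps O-3 (chain numbering) as a methyl ether, and releases the open keto ester only in the flask of the key step.
- The free dioxo ester has a labile centre at C2 and is drawn without configuration.

Assumption: the phenol, diketene, the difluoroaldehyde, the bromophenol and the boronic acid used as building blocks are taken as purchasable.

Step 1
Reactants: 1 2,4,6-trimethoxyphenol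
Product: 2 2-(benzyloxy)-1,3,5-trimethoxybenzene
Conditions: BnBr, K2CO3, DMF, rt, Ar
Reagents that add atoms: benzyl bromide, BrCc1ccccc1
Why: Williamson ether synthesis, in which the phenoxide of 1 is alkylated by benzyl bromide so that the one ring D oxygen destined for the diaryl ether carries a group removable without touching any methyl ether.

Step 2
Reactants: 2 2-(benzyloxy)-1,3,5-trimethoxybenzene
Product: 4 3-(benzyloxy)-2,4,6-trimethoxybenzaldehyde, via aryl iminium chloride 3 (not isolated)
Conditions: POCl3, DMF, 0 °C to rt; then ice-water, aq NaOH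
Reagents that add atoms: N,N-dimethylformamide, CN(C)C=O (formyl carbon); water, O (carbonyl oxygen); phosphoryl chloride, O=P(Cl)(Cl)Cl (chloride counter-ion of 3 only)
Why: Vilsmeier–Haack formylation attacks one of the two equivalent free ring positions, each activated by three methoxy groups, and the iminium group of 3 deactivates the ring against a second attack.

Step 3
Reactants: 4 3-(benzyloxy)-2,4,6-trimethoxybenzaldehyde
Product: 5 2-(benzyloxy)-1,3,5-trimethoxy-4-[2-(methylsulfanyl)-2-(methylsulfinyl)ethenyl]benzene
Conditions: MeS(O)CH2SMe, BnMe3NOH (Triton B, cat.), THF, reflux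
Reagents that add atoms: methyl (methylsulfinyl)methyl sulfide, CSCS(C)=O
Why: Knoevenagel-type condensation of the stabilised dithioacetal S-oxide carbanion with a non-enolisable aldehyde, run without any oxidant or electrophile that could attack the electron-rich ring or its last free C–H.

Step 4
Reactants: 5 2-(benzyloxy)-1,3,5-trimethoxy-4-[2-(methylsulfanyl)-2-(methylsulfinyl)ethenyl]benzene
Product: 6 methyl [3-(benzyloxy)-2,4,6-trimethoxyphenyl]acetate
Conditions: HCl, MeOH, rt to 50 °C
Reagents that add atoms: methanol, CO
Why: Acid methanolysis of a ketene dithioacetal S-oxide, in which protonation at the benzylic carbon, addition of methanol and internal redox loss of both sulfur groups leave the one-carbon homologated ester while benzyl and methyl ethers are stable to methanolic HCl.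

Step 5
Reactants: 6 methyl [3-(benzyloxy)-2,4,6-trimethoxyphenyl]acetate; 7 diketene
Product: 9 3-[3-(benzyloxy)-2,4,6-trimethoxyphenyl]-4-hydroxy-6-methyl-2H-pyran-2-one, via free dioxo ester 8 (not isolated)
Conditions: LiN(SiMe3)2 (2.2 equiv), THF, −78 °C; 7, −78 to −20 °C; AcOH; then DBU, PhMe, 80 °C
Reagents that add atoms: none
Why: Crossed Claisen acylation in which the ester enolate opens diketene at its lactone carbonyl (C-acetoacetylation, the second equivalent of base absorbing the acidic product), followed by the base-induced lactonisation typical of 3,5-dioxo esters, used here deliberately to lock the C2=C3 enol geometry and to single out O-3.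

Step 6
Reactants: 9 3-[3-(benzyloxy)-2,4,6-trimethoxyphenyl]-4-hydroxy-6-methyl-2H-pyran-2-one
Product: 10 3-[3-(benzyloxy)-2,4,6-trimethoxyphenyl]-4-methoxy-6-methyl-2H-pyran-2-one
Conditions: Me2SO4, K2CO3, acetone, reflux
Reagents that add atoms: dimethyl sulfate, COS(=O)(=O)OC
Why: O-Alkylation of the vinylogous acid with a hard methylating agent, which is the standard way from 4-hydroxy-6-methyl-2-pyranones to their 4-methoxy ethers and removes the acidic OH that would otherwise shield the lactone from alkoxide.

Step 7
Reactants: 10 3-[3-(benzyloxy)-2,4,6-trimethoxyphenyl]-4-methoxy-6-methyl-2H-pyran-2-one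
Product: 12 4-[3-(benzyloxy)-2,4,6-trimethoxyphenyl]-5-methoxybenzene-1,3-diol, via ring-opened keto ester 11 (not isolated)
Conditions: NaOMe (excess), MeOH, sealed tube, 180 °C, Ar; then aq HCl, 0 °C
Reagents that add atoms: sodium methoxide, [Na+].[O-]C (its methoxy group enters 11 as the ester OMe and leaves again on ring closure)
Why: Methoxide adds to the lactone carbonyl of 10 and opens the ring to 11, in which the former ring bond holds the ester carbon C1 and the C4 methylene on the same side of the C2=C3 double bond. Reversible enolisation of the C5 ketone towards the terminal methyl group gives the C6 enolate, which attacks C1; loss of methoxide and tautomerisation of the cyclohexadienone give ring E as its phenoxide (new bond C2–C3 of ring E). The closest known reactions are the Claisen (Dieckmann-type) cyclisation of 5-oxohexanoates to cyclohexane-1,3-diones and the alkoxide-induced isomerisation of 4-methoxy-6-methyl-2-pyranone to 5-methoxyresorcinol under the same conditions. The single ring closure is 6-(enolendo)-exo-trig, with C6 approaching C1 in the plane of the chain and thus away from the two ortho methoxy groups of ring D, which lie above and below that plane. The selectivity needed is C- over O-acylation: O-attack by the C5 enolate only regenerates neutral 10, which reopens, whereas C-attack is made irreversible by aromatisation and phenoxide formation, and because C2 bears no hydrogen the ester can never be switched off as its own enolate. No stereocentre is formed; the hindered D–E axis of 12 arises racemic and stops being stereogenic once ring E is symmetric (step 8).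

Step 8
Reactants: 12 4-[3-(benzyloxy)-2,4,6-trimethoxyphenyl]-5-methoxybenzene-1,3-diol
Product: 13 3-(benzyloxy)-2,2',4,4',6,6'-hexamethoxy-1,1'-biphenyl
Conditions: MeI, K2CO3, DMF, rt
Reagents that add atoms: iodomethane, CI
Why: Williamson O-methylation of the two remaining phenols, which caps ring E, makes it symmetric and leaves the benzyl ether as the only differentiated oxygen.

Step 9
Reactants: 13 3-(benzyloxy)-2,2',4,4',6,6'-hexamethoxy-1,1'-biphenyl
Product: 14 2,2',4,4',6,6'-hexamethoxy-[1,1'-biphenyl]-3-ol
Conditions: H2 (1 atm), Pd/C, EtOAc–MeOH, rt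
Reagents that add atoms: none
Why: Catalytic hydrogenolysis cleaves only the benzylic C–O bond, since aryl methyl ethers and the biaryl bond are inert to these conditions.

Step 10
Reactants: 15 2,6-difluoro-4-methoxybenzaldehyde; 16 4-bromo-2,6-dimethoxyphenol (2.3 equiv)
Product: 17 2,6-bis(4-bromo-2,6-dimethoxyphenoxy)-4-methoxybenzaldehyde
Conditions: K2CO3, DMSO, 120 °C, Ar
Reagents that add atoms: none
Why: Twofold nucleophilic aromatic substitution by addition–elimination, because both fluorides are ortho to the formyl group that stabilises the Meisenheimer adducts, so the two crowded B–O–C bonds are made without copper and the aryl bromides of 16 stay intact.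

Step 11
Reactants: 17 2,6-bis(4-bromo-2,6-dimethoxyphenoxy)-4-methoxybenzaldehyde
Product: 19 2,6-bis(4-bromo-2,6-dimethoxyphenoxy)-4-methoxyphenol, via aryl formate 18 (not isolated)
Conditions: mCPBA, CH2Cl2, 0 °C to rt; then K2CO3 (cat.), MeOH, rt, Ar
Reagents that add atoms: 3-chloroperoxybenzoic acid, OOC(=O)c1cccc(Cl)c1
Why: Baeyer–Villiger oxidation in which the 2,4,6-trioxygenated aryl group migrates in preference to hydride, followed by mild methanolysis of formate 18 to the phenol.

Step 12
Reactants: 19 2,6-bis(4-bromo-2,6-dimethoxyphenoxy)-4-methoxyphenol; 20 3,5-dimethoxyphenylboronic acid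
Product: 21 1,3-bis(4-bromo-2,6-dimethoxyphenoxy)-2-(3,5-dimethoxyphenoxy)-5-methoxybenzene
Conditions: Cu(OAc)2, pyridine, 4 Å MS, CH2Cl2, dry air, rt
Reagents that add atoms: none
Why: Chan–Lam O-arylation at room temperature, a coupling known to accept phenols flanked by two ortho substituents (for example 2,6-diiodophenols) when the boronic acid is unhindered, and one that leaves aryl bromides untouched.

Step 13
Reactants: 21 1,3-bis(4-bromo-2,6-dimethoxyphenoxy)-2-(3,5-dimethoxyphenoxy)-5-methoxybenzene; 14 2,2',4,4',6,6'-hexamethoxy-[1,1'-biphenyl]-3-ol (2.4 equiv)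
Product: 22 1,3-bis{4-[(2,2',4,4',6,6'-hexamethoxy[1,1'-biphenyl]-3-yl)oxy]-2,6-dimethoxyphenoxy}-2-(3,5-dimethoxyphenoxy)-5-methoxybenzene (nonadecamethyl ether of the target)
Conditions: CuI, picolinic acid, K3PO4, DMSO, 100 °C, Ar
Reagents that add atoms: none
Why: Twofold ligand-accelerated Ullmann diaryl ether synthesis, in which the hindrance lies on the phenol only (a case this catalyst system handles) because each ring C bromide has hydrogen in both ortho positions.

Step 14
Reactants: 22 nonadecamethyl ether of the target
Product: 23 CNP0227063.0, 3,5-bis{4-[(2,2',4,4',6,6'-hexahydroxy[1,1'-biphenyl]-3-yl)oxy]-2,6-dihydroxyphenoxy}-4-(3,5-dihydroxyphenoxy)phenol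
Conditions: BBr3 (excess), CH2Cl2, −78 °C to rt, Ar; then H2O, 0 °C
Reagents that add atoms: none
Why: Lewis acid-mediated cleavage of aryl methyl ethers, in which BBr3 binds each methoxy oxygen and bromide removes the methyl group by SN2, whereas diaryl ether and biaryl bonds offer no sp3 carbon and persist, so that hydrolysis of the aryl borates frees all nineteen phenols.

Compound list
1 | 2,4,6-trimethoxyphenol | Oc1c(OC)cc(OC)cc1OC | starting material
2 | 2-(benzyloxy)-1,3,5-trimethoxybenzene | COc1cc(OC)c(OCc2ccccc2)c(OC)c1 | intermediate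
3 | N-{[3-(benzyloxy)-2,4,6-trimethoxyphenyl]methylidene}-N-methylmethanaminium chloride (not isolated) | C[N+](C)=Cc1c(OC)cc(OC)c(OCc2ccccc2)c1OC.[Cl-] | intermediate
4 | 3-(benzyloxy)-2,4,6-trimethoxybenzaldehyde | O=Cc1c(OC)cc(OC)c(OCc2ccccc2)c1OC | intermediate
5 | 2-(benzyloxy)-1,3,5-trimethoxy-4-[2-(methylsulfanyl)-2-(methylsulfinyl)ethenyl]benzene (alkene geometry and sulfur configuration not controlled, both lost in step 4) | CSC(=Cc1c(OC)cc(OC)c(OCc2ccccc2)c1OC)S(C)=O | intermediate
6 | methyl [3-(benzyloxy)-2,4,6-trimethoxyphenyl]acetate | COC(=O)Cc1c(OC)cc(OC)c(OCc2ccccc2)c1OC | intermediate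
7 | diketene (4-methylideneoxetan-2-one) | C=C1CC(=O)O1 | starting material
8 | methyl 2-[3-(benzyloxy)-2,4,6-trimethoxyphenyl]-3,5-dioxohexanoate (racemic, labile C2, drawn flat; not isolated) | COC(=O)C(C(=O)CC(C)=O)c1c(OC)cc(OC)c(OCc2ccccc2)c1OC | intermediate
9 | 3-[3-(benzyloxy)-2,4,6-trimethoxyphenyl]-4-hydroxy-6-methyl-2H-pyran-2-one (racemic about the hindered axis) | Cc1cc(O)c(-c2c(OC)cc(OC)c(OCc3ccccc3)c2OC)c(=O)o1 | intermediate
10 | 3-[3-(benzyloxy)-2,4,6-trimethoxyphenyl]-4-methoxy-6-methyl-2H-pyran-2-one (racemic about the hindered axis) | Cc1cc(OC)c(-c2c(OC)cc(OC)c(OCc3ccccc3)c2OC)c(=O)o1 | intermediate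
11 | methyl (2E)-2-[3-(benzyloxy)-2,4,6-trimethoxyphenyl]-3-methoxy-5-oxohex-2-enoate (ester carbon and C4 cis; 3-O-methyl enol ether of 8; not isolated) | COC(=O)/C(c1c(OC)cc(OC)c(OCc2ccccc2)c1OC)=C(/OC)CC(C)=O | intermediate
12 | 4-[3-(benzyloxy)-2,4,6-trimethoxyphenyl]-5-methoxybenzene-1,3-diol (racemic about the D–E axis) | COc1cc(O)cc(O)c1-c1c(OC)cc(OC)c(OCc2ccccc2)c1OC | intermediate
13 | 3-(benzyloxy)-2,2',4,4',6,6'-hexamethoxy-1,1'-biphenyl | COc1cc(OC)c(-c2c(OC)cc(OC)c(OCc3ccccc3)c2OC)c(OC)c1 | intermediate
14 | 2,2',4,4',6,6'-hexamethoxy-[1,1'-biphenyl]-3-ol | COc1cc(OC)c(-c2c(OC)cc(OC)c(O)c2OC)c(OC)c1 | intermediate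
15 | 2,6-difluoro-4-methoxybenzaldehyde | COc1cc(F)c(C=O)c(F)c1 | starting material
16 | 4-bromo-2,6-dimethoxyphenol | COc1cc(Br)cc(OC)c1O | starting material
17 | 2,6-bis(4-bromo-2,6-dimethoxyphenoxy)-4-methoxybenzaldehyde | COc1cc(Oc2c(OC)cc(Br)cc2OC)c(C=O)c(Oc2c(OC)cc(Br)cc2OC)c1 | intermediate
18 | 2,6-bis(4-bromo-2,6-dimethoxyphenoxy)-4-methoxyphenyl formate (not isolated) | COc1cc(Oc2c(OC)cc(Br)cc2OC)c(OC=O)c(Oc2c(OC)cc(Br)cc2OC)c1 | intermediate
19 | 2,6-bis(4-bromo-2,6-dimethoxyphenoxy)-4-methoxyphenol | COc1cc(Oc2c(OC)cc(Br)cc2OC)c(O)c(Oc2c(OC)cc(Br)cc2OC)c1 | intermediate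
20 | 3,5-dimethoxyphenylboronic acid | COc1cc(OC)cc(B(O)O)c1 | starting material
21 | 1,3-bis(4-bromo-2,6-dimethoxyphenoxy)-2-(3,5-dimethoxyphenoxy)-5-methoxybenzene | COc1cc(OC)cc(Oc2c(Oc3c(OC)cc(Br)cc3OC)cc(OC)cc2Oc2c(OC)cc(Br)cc2OC)c1 | intermediate
22 | 1,3-bis{4-[(2,2',4,4',6,6'-hexamethoxy[1,1'-biphenyl]-3-yl)oxy]-2,6-dimethoxyphenoxy}-2-(3,5-dimethoxyphenoxy)-5-methoxybenzene | COc1cc(OC)cc(Oc2c(Oc3c(OC)cc(Oc4c(OC)cc(OC)c(-c5c(OC)cc(OC)cc5OC)c4OC)cc3OC)cc(OC)cc2Oc2c(OC)cc(Oc3c(OC)cc(OC)c(-c4c(OC)cc(OC)cc4OC)c3OC)cc2OC)c1 | intermediate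
23 | CNP0227063.0, 3,5-bis{4-[(2,2',4,4',6,6'-hexahydroxy[1,1'-biphenyl]-3-yl)oxy]-2,6-dihydroxyphenoxy}-4-(3,5-dihydroxyphenoxy)phenol | Oc1cc(O)cc(Oc2c(Oc3c(O)cc(Oc4c(O)cc(O)c(-c5c(O)cc(O)cc5O)c4O)cc3O)cc(O)cc2Oc2c(O)cc(Oc3c(O)cc(O)c(-c4c(O)cc(O)cc4O)c3O)cc2O)c1 | target

Total step count: 14. Longest linear sequence: 11 steps (steps 1–9, 13 and 14). The A–B–C dibromide branch (steps 10–12) runs in parallel.

Steps most likely to fail

Step 7. The hindered lactone carbonyl may resist methoxide. Demethylation of the vinylogous ester, or retro-Claisen loss of the acetyl end, may also outrun the ring closure at the temperature required. The fallback sets out from 2 and comes back at 13, and it brings ring E in ready-made.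
- Bromination of 2 with NBS in MeCN at 0 °C should give 2-(benzyloxy)-4-bromo-1,3,5-trimethoxybenzene F1.
- 1,3,5-Trimethoxybenzene is lithiated between two methoxy groups (n-BuLi, THF) and transmetallated with ZnCl2 to chloro(2,4,6-trimethoxyphenyl)zinc F2.
- Negishi coupling of the two (Pd2(dba)3, RuPhos, THF, 70 °C), a catalyst system made for biaryls with four ortho substituents, leads directly to 13.

Step 13. C–O bond formation with the electron-rich, doubly ortho-substituted phenoxide may be slow. Hydrodebromination and stalling after the first coupling could then compete. The fallback sets out from 21 and comes back at 22, and it changes the coupling partner on ring C from halide to boron.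
- Twofold bromine–lithium exchange on 21 (n-BuLi, THF, −78 °C), B(OMe)3 and acidic work-up should give {[2-(3,5-dimethoxyphenoxy)-5-methoxy-1,3-phenylene]bis[oxy(3,5-dimethoxy-4,1-phenylene)]}diboronic acid F4.
- F4 is joined to 14 by Chan–Lam coupling (Cu(OAc)2, pyridine, 4 Å MS, CH2Cl2, air, rt). This oxidative coupling runs at room temperature and accepts 2,6-disubstituted phenols when the boronic acid is unhindered.

Step 5. Proton transfer from diketene, its base-induced oligomerisation, or O-acylation of the hindered enolate may consume the reagents before C-acylation occurs. The fallback sets out from 6 and comes back at 8, and it grows the chain in two acetyl units by standard Claisen chemistry.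
- The lithium enolate of 6 is acetylated with 1-acetylimidazole to methyl 2-[3-(benzyloxy)-2,4,6-trimethoxyphenyl]-3-oxobutanoate F3.
- The 2,4-dianion of F3 (NaH, then n-BuLi, THF, 0 °C) is acetylated at its terminal carbon with N-methoxy-N-methylacetamide to give 8.
- 8 is lactonised with DBU as in step 5.

Further compounds
F1 | step 7 | 2-(benzyloxy)-4-bromo-1,3,5-trimethoxybenzene | COc1cc(OC)c(OCc2ccccc2)c(OC)c1Br
F2 | step 7 | chloro(2,4,6-trimethoxyphenyl)zinc | COc1cc(OC)c([Zn]Cl)c(OC)c1
F3 | step 5 | methyl 2-[3-(benzyloxy)-2,4,6-trimethoxyphenyl]-3-oxobutanoate (racemic, labile centre, drawn flat) | COC(=O)C(C(C)=O)c1c(OC)cc(OC)c(OCc2ccccc2)c1OC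
F4 | step 13 | {[2-(3,5-dimethoxyphenoxy)-5-methoxy-1,3-phenylene]bis[oxy(3,5-dimethoxy-4,1-phenylene)]}diboronic acid | COc1cc(OC)cc(Oc2c(Oc3c(OC)cc(B(O)O)cc3OC)cc(OC)cc2Oc2c(OC)cc(B(O)O)cc2OC)c1
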